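The benzene ring is numbered C1 (CH2SO2CH3), C2 (Br), C3 and C4 (OH), C5 and C6 (Br) and is cut at C1–C2 and C4–C5. One Lewis-acid [3+3] benzannulation makes both bonds and the ring. It exploits the contiguous C2–C3–C4 unit, whose two oxygens and a C2 ester (a placeholder for bromine) map onto the bis(silyl enol ether) of methyl 4-methoxyacetoacetate, a 1,3-dinucleophile. The partner C5–C6–C1 is a β-keto acetal, a 1,3-dielectrophile that already carries the sulfone arm on its ketone carbon. The resulting salicylate is hydrolysed, demethylated and brominated three times, once with loss of CO2.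

Key step: step 4

Assumption: alkene geometries of the silyl enol ethers that are not drawn as defined are taken as inconsequential, because each of these alkenes ends inside the aromatic ring. The target has no stereocentre.

Step 1
Reactants: 1 methyl 4-methoxy-3-oxobutanoate
Product: 2 methyl 4-methoxy-3-(trimethylsilyloxy)but-2-enoate
Conditions: Me3SiCl (1.5 equiv), Et3N (1.6 equiv), toluene, 20 °C; filtration under argon
Reagents that add atoms: chlorotrimethylsilane, C[Si](C)(C)Cl
Why: O-silylation of a β-keto ester under soft enolisation, in which the amine removes the acidic proton between the two carbonyl groups and the oxophilic silicon is taken up at the ketone oxygen to give the ester-conjugated silyl enol ether.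

Step 2
Reactants: 2 methyl 4-methoxy-3-(trimethylsilyloxy)but-2-enoate
Product: 4 (3Z)-1,4-dimethoxy-1,3-bis(trimethylsilyloxy)buta-1,3-diene, via lithium dienolate 3 (not isolated)
Conditions: LiN(iPr)2 (1.3 equiv), THF, −78 °C; then Me3SiCl (1.5 equiv), −78 → 20 °C; hexane, filtration under argon, used crude
Reagents that add atoms: chlorotrimethylsilane, C[Si](C)(C)Cl
Why: Kinetic γ-deprotonation of the β-silyloxy enoate by the hindered amide gives the extended dienolate 3, which silicon traps on the ester oxygen (dienolate O-silylation, the standard second stage in making 1,3-bis(silyloxy)dienes), and the 3Z geometry usually obtained does not matter because C4 becomes an arene carbon.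

Step 3
Reactants: 5 dimethyl sulfone; 6 methyl 3,3-dimethoxypropanoate
Product: 8 4,4-dimethoxy-1-(methylsulfonyl)butan-2-one, via lithiated dimethyl sulfone 7 (not isolated)
Conditions: 5 (2.2 equiv), n-BuLi (2.1 equiv), THF, −78 → 0 °C; then 6 (1 equiv, slow addition), −78 → −20 °C; aq. NH4Cl
Reagents that add atoms: none
Why: Claisen-type acylation of an α-sulfonyl carbanion by an ester, in which the second equivalent of 7 deprotonates the acidic β-keto sulfone as it forms and so blocks over-addition, while low temperature and slow addition keep carbonyl attack ahead of E1cB loss of methoxide from 6, as in the analogous acylation of lithiated methylphosphonates by the same ester.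

Step 4
Reactants: 4 (3Z)-1,4-dimethoxy-1,3-bis(trimethylsilyloxy)buta-1,3-diene; 8 4,4-dimethoxy-1-(methylsulfonyl)butan-2-one
Product: 11 methyl 2-hydroxy-3-methoxy-6-[(methylsulfonyl)methyl]benzoate, via open-chain adduct 9 (not isolated), via cyclic aldol 10 (not isolated)
Conditions: 4 (1.5 equiv), TiCl4 (2 equiv, added last), 4 Å molecular sieves, CH2Cl2, −78 → 20 °C; then 1 M aq. HCl
Reagents that add atoms: none
Why: TiCl4 activates the dimethyl acetal of 8 by abstracting one methoxide, and the methoxy-bearing terminus of 4, the most nucleophilic carbon of the diene, attacks that carbon in a vinylogous Mukaiyama-type addition that forms C4–C5 and gives 9. The β-keto ester enol silane that remains in 9 then adds through C2 to the titanium-bound ketone, forming C1–C2 and closing the single ring as aldol 10; the closure is 6-exo-trig at the carbonyl, (enolexo) when the nucleophile is read as the ester enolate and (enolendo) when it is read as the C3 enolate, and both modes are favoured for a six-membered ring. E1cB loss of the C5 methoxy group (β to the C3 ketone), dehydration at C1 and enolisation of C3 aromatise 10 to 11, so the transient stereocentres of 9 and 10 are erased and none has to be controlled. The closest known reaction is the TiCl4-mediated formal [3+3] cyclocondensation of 1,3-bis(silyloxy)buta-1,3-dienes with β-keto acetals, which places the ketone substituent ortho to the ester. The selectivity needed is regiochemical (arm on C1 beside the ester, not on C5 beside the methoxy group) and is secured by matching the stronger electrophile (ionised acetal carbon rather than ketone carbon) with the stronger nucleophile (diene terminus rather than C2). Two equivalents of TiCl4 are used because the keto sulfone should hold one as a six-membered chelate, and the absence of any amine base at low temperature should keep the acidic CH2 between ketone and sulfone from enolising.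

Step 5
Reactants: 11 methyl 2-hydroxy-3-methoxy-6-[(methylsulfonyl)methyl]benzoate
Product: 12 2-hydroxy-3-methoxy-6-[(methylsulfonyl)methyl]benzoic acid
Conditions: NaOH (6 equiv), MeOH–H2O, reflux; then 1 M aq. HCl, 0 °C
Reagents that add atoms: sodium hydroxide, [Na+].[OH-]
Why: Saponification (acyl-oxygen ester hydrolysis), run hot because the ester is flanked on both sides, and placed before the ether cleavage because the only phenoxide present (on C3) is meta to C1 while the para oxygen on C4 is still methylated, so methanesulfinate cannot be expelled through a quinone methide.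

Step 6
Reactants: 12 2-hydroxy-3-methoxy-6-[(methylsulfonyl)methyl]benzoic acid
Product: 13 2,3-dihydroxy-6-[(methylsulfonyl)methyl]benzoic acid
Conditions: BBr3 (5 equiv), CH2Cl2, −78 → 20 °C; then H2O, 0 °C
Reagents that add atoms: none
Why: Lewis-acid cleavage of an aryl methyl ether, in which boron binds the C4 ether oxygen and bromide removes the methyl group by SN2, while the acid, the phenol and the sulfone only take up extra reagent reversibly and are released on hydrolysis.

Step 7
Reactants: 13 2,3-dihydroxy-6-[(methylsulfonyl)methyl]benzoic acid
Product: 15 3,4,6-tribromo-5-[(methylsulfonyl)methyl]benzene-1,2-diol, via dibromo acid 14 (not isolated)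
Conditions: Br2 (3.3 equiv), NaOAc (3 equiv), AcOH–H2O, dark, 20 → 50 °C; then aq. Na2S2O4
Reagents that add atoms: bromine, BrBr
Why: Electrophilic aromatic bromination first fills C6 (para to the C3 hydroxyl) and C5 (ortho to the C4 hydroxyl) to give 14, after which ipso attack at C2 (ortho to the C3 hydroxyl) with loss of CO2 (bromodecarboxylation of a salicylic acid) installs the third bromine, the acetate buffer and water favouring the ionised carboxyl group needed for that loss, the dark suppressing benzylic radical bromination and the reducing work-up returning any over-oxidised material to the catechol.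

Compound list
1 | methyl 4-methoxy-3-oxobutanoate | COCC(=O)CC(=O)OC | starting material
2 | methyl 4-methoxy-3-(trimethylsilyloxy)but-2-enoate (alkene geometry undefined) | COCC(O[Si](C)(C)C)=CC(=O)OC | intermediate
3 | lithium (3Z)-1,4-dimethoxy-3-(trimethylsilyloxy)buta-1,3-dien-1-olate | CO/C=C(\O[Si](C)(C)C)C=C(OC)[O-].[Li+] | intermediate
4 | (3Z)-1,4-dimethoxy-1,3-bis(trimethylsilyloxy)buta-1,3-diene | CO/C=C(\O[Si](C)(C)C)C=C(OC)O[Si](C)(C)C | intermediate
5 | dimethyl sulfone | CS(C)(=O)=O | starting material
6 | methyl 3,3-dimethoxypropanoate | COC(OC)CC(=O)OC | starting material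
7 | [(methylsulfonyl)methyl]lithium | [Li]CS(C)(=O)=O | intermediate
8 | 4,4-dimethoxy-1-(methylsulfonyl)butan-2-one | COC(OC)CC(=O)CS(C)(=O)=O | intermediate
9 | methyl 4,5-dimethoxy-8-(methylsulfonyl)-7-oxo-3-(trimethylsilyloxy)oct-2-enoate (diastereomer mixture, erased in the same step) | COC(=O)C=C(O[Si](C)(C)C)C(OC)C(OC)CC(=O)CS(C)(=O)=O | intermediate
10 | methyl 2-hydroxy-4,5-dimethoxy-2-[(methylsulfonyl)methyl]-6-oxocyclohexane-1-carboxylate (drawn neutral, diastereomer mixture, erased in the same step) | COC(=O)C1C(=O)C(OC)C(OC)CC1(O)CS(C)(=O)=O | intermediate
11 | methyl 2-hydroxy-3-methoxy-6-[(methylsulfonyl)methyl]benzoate | COC(=O)c1c(O)c(OC)ccc1CS(C)(=O)=O | intermediate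
12 | 2-hydroxy-3-methoxy-6-[(methylsulfonyl)methyl]benzoic acid | OC(=O)c1c(O)c(OC)ccc1CS(C)(=O)=O | intermediate
13 | 2,3-dihydroxy-6-[(methylsulfonyl)methyl]benzoic acid | OC(=O)c1c(O)c(O)ccc1CS(C)(=O)=O | intermediate
14 | 3,4-dibromo-5,6-dihydroxy-2-[(methylsulfonyl)methyl]benzoic acid | OC(=O)c1c(O)c(O)c(Br)c(Br)c1CS(C)(=O)=O | intermediate
15 | 3,4,6-tribromo-5-[(methylsulfonyl)methyl]benzene-1,2-diol | CS(=O)(=O)Cc1c(Br)c(O)c(O)c(Br)c1Br | target

Total step count: 7. Longest linear sequence: 6 steps (1, 2, 4, 5, 6, 7).

Steps most likely to fail

Step 4. Chelation of TiCl4 by the keto sulfone may raise the reactivity of the ketone above that of the acetal and erode the regiocontrol. Proton transfer from the acidic methylene may also desilylate the diene before any C–C bond forms. The fallback sets out from 4 and returns at 12, and it brings in the sulfone only after the ring is built.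
- Diene 4 is cyclised under TiCl4 with commercial 4,4-dimethoxybutan-2-one (COC(OC)CC(C)=O), the parent electrophile of this reaction class, to give methyl 2-hydroxy-3-methoxy-6-methylbenzoate F1.
- Acetylation (Ac2O, pyridine) gives methyl 2-acetoxy-3-methoxy-6-methylbenzoate F2.
- Wohl–Ziegler bromination (NBS, AIBN, PhCF3, reflux) gives methyl 2-acetoxy-6-(bromomethyl)-3-methoxybenzoate F3.
- S-alkylation of NaSO2CH3 in DMF at 20 °C gives methyl 2-acetoxy-3-methoxy-6-[(methylsulfonyl)methyl]benzoate F4.
- The conditions of step 5 then remove acetate and methyl ester together and deliver 12.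

Step 7. Oxidation of the free catechol may outrun substitution, or the ipso attack at C2 may stall once two bromines have deactivated the ring. The fallback sets out from 12 and returns at 15. The bromination is moved ahead of the ether cleavage, so no catechol is exposed to bromine and more forcing conditions become tolerable. Acid 12 with excess Br2 and NaOAc in AcOH–H2O (20 → 70 °C) should undergo the same double substitution and bromodecarboxylation to give 2,4,5-tribromo-6-methoxy-3-[(methylsulfonyl)methyl]phenol F5. BBr3 in CH2Cl2 then frees the C4 hydroxyl as the last operation to give 15.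

Step 3. Deprotonation of the ester next to its carbonyl group, followed by E1cB loss of methoxide, may compete with acyl substitution. The fallback sets out from 6 (and 5) and returns at 8. It replaces acylation by carbonyl addition and oxidation.
- Ester 6 is reduced with i-Bu2AlH (CH2Cl2, −78 °C) to 3,3-dimethoxypropanal F6, which is used crude.
- One equivalent of 7, made from 5 as in step 3, adds to the aldehyde at −78 °C faster than it can enolise it, giving 4,4-dimethoxy-1-(methylsulfonyl)butan-2-ol F7 (racemic, the stereocentre being removed at once).
- Dess–Martin periodinane buffered with NaHCO3 in CH2Cl2 oxidises the alcohol to 8.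

Further compounds
F1 | step 4 | methyl 2-hydroxy-3-methoxy-6-methylbenzoate | COC(=O)c1c(O)c(OC)ccc1C
F2 | step 4 | methyl 2-acetoxy-3-methoxy-6-methylbenzoate | COC(=O)c1c(OC(C)=O)c(OC)ccc1C
F3 | step 4 | methyl 2-acetoxy-6-(bromomethyl)-3-methoxybenzoate | COC(=O)c1c(OC(C)=O)c(OC)ccc1CBr
F4 | step 4 | methyl 2-acetoxy-3-methoxy-6-[(methylsulfonyl)methyl]benzoate | COC(=O)c1c(OC(C)=O)c(OC)ccc1CS(C)(=O)=O
F5 | step 7 | 2,4,5-tribromo-6-methoxy-3-[(methylsulfonyl)methyl]phenol | COc1c(O)c(Br)c(CS(C)(=O)=O)c(Br)c1Br
F6 | step 3 | 3,3-dimethoxypropanal | COC(OC)CC=O
F7 | step 3 | 4,4-dimethoxy-1-(methylsulfonyl)butan-2-ol (racemic) | COC(OC)CC(O)CS(C)(=O)=O
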